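Retrosynthesis: the butenolide is opened at its lactone O–Cγ bond and at the Cβ–Cγ bond, giving a terminal alkyne (left half) and a (Z)-β-iodo dienoic acid (right half). The left chain is cut at three alkenes (two Horner–Wadsworth–Emmons, one Wittig), the right diene at its C8–C9 single bond (Stille), and the bicycle at its O3–C6 ether bond.
Enabling feature: the right end group is a 7-oxabicyclo[2.2.1]heptane whose ether oxygen bridges C3 and the quaternary C6, next to the tertiary carbinol C5. It is a constitutional isomer of a 3-hydroxy-5,6-epoxycyclohexane with hydroxyl and epoxide on opposite faces, so backside attack of O3 on C6 makes the O3–C6 bond, both oxolane rings and the C5/C6 stereo pair in one operation.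
Forward order: both carbocycles come from ketoisophorone through one (R)-silyloxy cyclohexenylmethanol. Right half: epoxide, iodoalkene, Stille coupling, transannular opening, iodide and acid. Left half: C4' oxidation and reduction, then three olefinations. The butenolide closes last, in the operation that joins the halves.
Stereochemistry: C3 of both rings comes from an enzymatic ene-reduction plus a trans-selective ketone hydrogenation. C5/C6 come from a reagent-controlled Sharpless epoxidation (C5 kept, C6 inverted in the key step), and C4' from hydride delivery anti to the C3' silyl ether. The E alkenes come from Takai, HWE and Wittig steps and from stereoretentive Stille and iododesilylation steps; the Z-ylidene comes from anti addition of the carboxylate to the alkyne.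

Key step: step 12

Remark: ring atoms carry carotenoid numbers (C1 = CMe2, C3 = carbinol, C5 = methyl-bearing carbon, C6 = chain-bearing carbon, C7/C8 = first chain alkene; primes mark the left ring). The change of descriptor at the silyloxy carbon (R in 8, S in 9 and 20) reflects CIP priorities only, not a change in space. TBS = tert-butyldimethylsilyl. All polyenes are handled under argon in dim light.

Step 1
Reactants: 1 ketoisophorone (2,6,6-trimethylcyclohex-2-ene-1,4-dione)
Product: 2 (6R)-2,2,6-trimethylcyclohexane-1,4-dione ((R)-levodione)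
Conditions: OYE2 (ene-reductase of baker's yeast), NADP+ (cat.), glucose dehydrogenase, D-glucose, phosphate buffer pH 7, 30 °C
Reagents that add atoms: none
Why: Flavoenzyme ene-reduction: hydride from the reduced flavin and a proton from the active site add trans across the enedione alkene on one face only, which should set the methyl-bearing carbon as R, a centre that merely steers step 2 and disappears in step 4.

Step 2
Reactants: 2 (R)-levodione
Product: 3 (4R,6R)-4-hydroxy-2,2,6-trimethylcyclohexanone (actinol; hydroxyl trans to the C6 methyl group)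
Conditions: H2 (10 bar), Raney Ni, MeOH, rt; crystallisation from i-Pr2O/hexane
Reagents that add atoms: none
Why: Heterogeneous ketone hydrogenation: only the unhindered C4 carbonyl reaches the nickel surface and hydrogen arrives from the equatorial side, away from the axial C2 methyl group, so the new carbinol should be axial, trans to the C6 methyl group and R, and crystallisation removes the cis isomer that would otherwise erode enantiopurity after step 4.

Step 3
Reactants: 3 actinol
Product: 4 (4R,6R)-4-(tert-butyldimethylsilyloxy)-2,2,6-trimethylcyclohexanone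
Conditions: TBSCl, imidazole, DMF, rt
Reagents that add atoms: tert-butyldimethylsilyl chloride, CC(C)(C)[Si](C)(C)Cl
Why: Imidazole-promoted silyl ether formation protects the only hydroxyl against the base, palladium and hydride steps that follow.

Step 4
Reactants: 4 silyloxy ketone
Product: 6 (4R)-4-(tert-butyldimethylsilyloxy)-2,6,6-trimethylcyclohex-1-en-1-yl trifluoromethanesulfonate, via lithium enolate 5 (not isolated)
Conditions: LiN(i-Pr)2, THF, −78 to 0 °C; then PhNTf2, −78 °C to rt
Reagents that add atoms: N-phenylbis(trifluoromethanesulfonimide), O=S(=O)(N(c1ccccc1)S(=O)(=O)C(F)(F)F)C(F)(F)F; lithium diisopropylamide, [Li]N(C(C)C)C(C)C (its lithium stays only in 5)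
Why: Enolate O-triflation: C6–H is the only α-hydrogen, so deprotonation can give just one enolate, whose trapping should furnish the tetrasubstituted enol triflate, erase the methyl stereocentre and leave the silyloxy carbon as the sole (R) stereocentre.

Step 5
Reactants: 6 enol triflate
Product: 7 methyl (4R)-4-(tert-butyldimethylsilyloxy)-2,6,6-trimethylcyclohex-1-ene-1-carboxylate
Conditions: CO (1 atm), Pd(OAc)2 (5 mol %), PPh3 (10 mol %), Et3N, MeOH/DMF, 50 °C
Reagents that add atoms: carbon monoxide, [C-]#[O+]; methanol, CO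
Why: Palladium-catalysed alkoxycarbonylation of an enol triflate: oxidative addition to zerovalent palladium formed in situ, CO insertion and methanolysis of the acylpalladium species add the C7 carbon without touching the silyl ether.

Step 6
Reactants: 7 methyl ester
Product: 8 [(4R)-4-(tert-butyldimethylsilyloxy)-2,6,6-trimethylcyclohex-1-en-1-yl]methanol
Conditions: i-Bu2AlH, CH2Cl2, −78 to 0 °C; aq Rochelle salt
Reagents that add atoms: none
Why: 1,2-Reduction of the hindered enoate with i-Bu2AlH should give the allylic alcohol from which both end groups are drawn, the silyl ether being inert.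

Step 7
Reactants: 8 allylic alcohol
Product: 9 [(1R,4S,6R)-4-(tert-butyldimethylsilyloxy)-2,2,6-trimethyl-7-oxabicyclo[4.1.0]heptan-1-yl]methanol (epoxide anti to the silyl ether)
Conditions: Ti(OiPr)4 (20 mol %), D-(−)-diethyl tartrate (25 mol %), t-BuOOH (decane), 4 Å MS, CH2Cl2, −20 °C
Reagents that add atoms: tert-butyl hydroperoxide, CC(C)(C)OO
Why: Sharpless asymmetric epoxidation: D-(−)-diethyl tartrate, the enantiomer that turns E allylic alcohols into (2R,3R)-epoxy alcohols, should deliver oxygen to the C5=C6 face opposite the C3 silyl ether, which is also the more open face, so C5 (R) and C6 are set together under reagent control.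

Step 8
Reactants: 9 epoxy alcohol
Product: 10 (1S,4S,6R)-4-(tert-butyldimethylsilyloxy)-2,2,6-trimethyl-7-oxabicyclo[4.1.0]heptane-1-carbaldehyde
Conditions: Dess–Martin periodinane, pyridine, CH2Cl2, 0 °C to rt
Reagents that add atoms: none
Why: Dess–Martin oxidation under pyridine buffering converts the hindered primary alcohol into the aldehyde without acid that could open the epoxide, and the α-carbon is quaternary so nothing can epimerise.

Step 9
Reactants: 10 epoxy aldehyde
Product: 11 (1S,4S,6R)-4-(tert-butyldimethylsilyloxy)-1-[(E)-2-iodoethenyl]-2,2,6-trimethyl-7-oxabicyclo[4.1.0]heptane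
Conditions: CrCl2, CHI3, THF, 0 °C to rt
Reagents that add atoms: iodoform, C(I)(I)I
Why: Takai iodo-olefination: the geminal dichromium reagent made from CHI3 adds to the aldehyde and the bulky quaternary neighbour should enforce the E alkene, while the neutral medium leaves epoxide and silyl ether alone.

Step 10
Reactants: 11 silylated iodoalkene
Product: 12 (1R,3S,6S)-6-[(E)-2-iodoethenyl]-1,5,5-trimethyl-7-oxabicyclo[4.1.0]heptan-3-ol (carotenoid numbering 3S,5R,6S; hydroxyl anti to the epoxide)
Conditions: Bu4NF, THF, 0 °C to rt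
Reagents that add atoms: none
Why: Fluoride desilylation frees the C3 hydroxyl before a C-silyl group enters the molecule, and neither the epoxide nor the E iodoalkene, whose β-hydrogen is cis to iodine, should react at this temperature.

Step 11
Reactants: 12 hydroxy epoxy iodoalkene; 13 methyl 3-(trimethylsilyl)propiolate
Product: 15 methyl (2Z)-2-{(E)-2-[(1S,4S,6R)-4-hydroxy-2,2,6-trimethyl-7-oxabicyclo[4.1.0]heptan-1-yl]ethenyl}-3-(trimethylsilyl)prop-2-enoate (silicon cis to the ester), via α-stannyl β-silyl acrylate 14 (not isolated)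
Conditions: 13, Bu3SnH, Pd(PPh3)4 (5 mol %), THF, 0 °C to rt; then 12, CuI (20 mol %), DMF, 45 °C
Reagents that add atoms: tributyltin hydride, CCCC[SnH](CCCC)CCCC (tin stays only in 14; only its hydrogen reaches 15)
Why: Palladium-catalysed syn-hydrostannation followed by Stille coupling: hydride goes to the silyl-bearing carbon and tin to the carbon α to the ester, so silicon ends cis to the ester, and the CuI-assisted coupling should join the two sp2 carbons with retention on both sides while tolerating hydroxyl and epoxide.

Step 12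
Reactants: 15 hydroxy epoxy silyl dienoate
Product: 16 methyl (2Z)-2-{(E)-2-[(1R,2R,4S)-2-hydroxy-2,6,6-trimethyl-7-oxabicyclo[2.2.1]heptan-1-yl]ethenyl}-3-(trimethylsilyl)prop-2-enoate (carotenoid numbering 3S,5R,6R)
Conditions: BF3·OEt2 (0.3 equiv), CH2Cl2, −78 to −30 °C; Et3N quench
Reagents that add atoms: none
Why: BF3 binds the epoxide oxygen, the six-membered ring moves into a boat that brings the C3 hydroxyl behind C6 on the face opposite the C6–O bond, and O3 displaces that oxygen in a loose intramolecular SN2 process while the C5–O bond stays intact and becomes the tertiary alcohol. The closest known reaction type is the Lewis-acid transannular opening of anti 3-hydroxy-5,6-epoxy carotenoid end groups carrying an acceptor-substituted side chain, which gives 3,6-epoxy-5-ols. The single new bond closes two oxolanes: ring O3–C3–C2–C1–C6 forms in 5-exo-tet mode (C5 and the leaving oxygen lie outside it) and ring O3–C3–C4–C5–C6 in formal 5-endo-tet mode (C5 lies inside it), the usual endo penalty being lifted because the boat already aligns O3 with the rear lobe of the C6–O bond. C6 is the only centre that changes: it is inverted (S to R) because the tether can reach it only from the face anti to the epoxide, whereas C5 keeps the configuration set in step 7 and C3 keeps its C–O bond. The step needs attack at C6 rather than C5, no C5–O ionisation with ring contraction and no 5,8-furanoid closure. Attack at C5 would build an oxetane, C6–O is the allylic and weaker bond, the ester-bearing diene keeps cation character at C8 low, and the low temperature with substoichiometric acid spares the electron-poor vinylsilane.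

Step 13
Reactants: 16 oxanorbornane silyl dienoate
Product: 17 methyl (2Z)-2-{(E)-2-[(1R,2R,4S)-2-hydroxy-2,6,6-trimethyl-7-oxabicyclo[2.2.1]heptan-1-yl]ethenyl}-3-iodoprop-2-enoate (iodine cis to the ester)
Conditions: NIS, 2,6-lutidine (0.2 equiv), (CF3)2CHOH, 0 °C, dark
Reagents that add atoms: N-iodosuccinimide, O=C1CCC(=O)N1I
Why: Electrophilic ipso-iododesilylation: the iodonium source attacks the silyl-bearing carbon because the resulting cation is β to silicon and allylic, and loss of silicon after least-motion rotation should retain the geometry.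

Step 14
Reactants: 17 iodo ester
Product: 18 (2Z)-2-{(E)-2-[(1R,2R,4S)-2-hydroxy-2,6,6-trimethyl-7-oxabicyclo[2.2.1]heptan-1-yl]ethenyl}-3-iodoprop-2-enoic acid
Conditions: LiOH, THF/MeOH/H2O, 0 °C to rt; then cold 0.5 M HCl to pH 3
Reagents that add atoms: lithium hydroxide, [Li+].[OH-]
Why: Saponification of the methyl ester: the α-carbon carries no hydrogen, so hydrogen iodide cannot be eliminated, and the mild temperature should keep hydroxide from attacking the iodo-bearing carbon.

Step 15
Reactants: 8 allylic alcohol
Product: 19 [(4R)-4-(tert-butyldimethylsilyloxy)-2,6,6-trimethylcyclohex-1-en-1-yl]methyl pivalate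
Conditions: t-BuCOCl, pyridine, DMAP (cat.), CH2Cl2, 0 °C to rt
Reagents that add atoms: pivaloyl chloride, CC(C)(C)C(=O)Cl
Why: Acylation as the bulky pivalate deactivates the CH2O position toward the coming C–H oxidation and gives an ester that survives the borohydride of step 17.

Step 16
Reactants: 19 pivalate
Product: 20 [(4S)-4-(tert-butyldimethylsilyloxy)-2,6,6-trimethyl-3-oxocyclohex-1-en-1-yl]methyl pivalate (ketone at C4')
Conditions: Rh2(cap)4 (1 mol %; cap = caprolactamate), 70 % aq t-BuOOH, ClCH2CH2Cl, 40 °C
Reagents that add atoms: tert-butyl hydroperoxide, CC(C)(C)OO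
Why: Dirhodium-catalysed allylic C–H oxidation (hydrogen abstraction by the t-BuOO radical, peroxide capture, loss of t-BuOH): the ring CH2 at C4' is the only secondary allylic site, the C5' methyl group is primary and the CH2OPiv group is deactivated and shielded, so the enone should form at C4' with C3' untouched.

Step 17
Reactants: 20 silyloxy enone
Product: 21 [(3R,4S)-4-(tert-butyldimethylsilyloxy)-3-hydroxy-2,6,6-trimethylcyclohex-1-en-1-yl]methyl pivalate (hydroxyl cis to the silyl ether)
Conditions: Li[HB(s-Bu)3] (L-Selectride), THF, −78 °C; aq NH4Cl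
Reagents that add atoms: none
Why: Sterically controlled 1,2-reduction of an α-silyloxy enone: the bulky borohydride should approach C4' from the face opposite the C3' silyl ether, which places the new hydroxyl cis to it (4'R), and the fully substituted, hindered β-carbon disfavours conjugate reduction.

Step 18
Reactants: 21 cis hydroxy silyl ether
Product: 22 [(3R,4S)-3,4-bis(tert-butyldimethylsilyloxy)-2,6,6-trimethylcyclohex-1-en-1-yl]methyl pivalate
Conditions: TBSOTf, 2,6-lutidine, CH2Cl2, 0 °C
Reagents that add atoms: tert-butyldimethylsilyl triflate, CC(C)(C)[Si](C)(C)OS(=O)(=O)C(F)(F)F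
Why: Silylation with the reactive triflate covers the hindered allylic hydroxyl under non-acidic conditions, so that it cannot ionise.

Step 19
Reactants: 22 bis(silyl) pivalate
Product: 23 [(3R,4S)-3,4-bis(tert-butyldimethylsilyloxy)-2,6,6-trimethylcyclohex-1-en-1-yl]methanol
Conditions: i-Bu2AlH, CH2Cl2, −78 °C; aq Rochelle salt
Reagents that add atoms: none
Why: Reductive cleavage of the pivalate with i-Bu2AlH frees the primary allylic alcohol and leaves both silyl ethers in place.

Step 20
Reactants: 23 allylic alcohol
Product: 24 (3R,4S)-3,4-bis(tert-butyldimethylsilyloxy)-2,6,6-trimethylcyclohex-1-ene-1-carbaldehyde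
Conditions: MnO2, CH2Cl2, rt
Reagents that add atoms: none
Why: Allylic alcohol oxidation with MnO2 takes the single free allylic hydroxyl to the aldehyde and stops there.

Step 21
Reactants: 24 C10 aldehyde; 25 triethyl (E)-3-methyl-4-phosphonocrotonate
Product: 27 ethyl (2E,4E)-5-[(3R,4S)-3,4-bis(tert-butyldimethylsilyloxy)-2,6,6-trimethylcyclohex-1-en-1-yl]-3-methylpenta-2,4-dienoate, via lithiated C5 phosphonate 26 (not isolated)
Conditions: 25, n-BuLi, THF/DMPU, −78 °C; then 24, −78 to 0 °C
Reagents that add atoms: n-butyllithium, [Li]CCCC (its lithium stays only in 26)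
Why: Horner–Wadsworth–Emmons olefination with the vinylogous phosphonate: the stabilised anion should give the E C7'=C8' alkene with the hindered aldehyde, and the E geometry of the reagent's own alkene is carried into C9'=C10'.

Step 22
Reactants: 27 C15 trienoate
Product: 28 (2E,4E)-5-[(3R,4S)-3,4-bis(tert-butyldimethylsilyloxy)-2,6,6-trimethylcyclohex-1-en-1-yl]-3-methylpenta-2,4-dien-1-ol
Conditions: i-Bu2AlH, CH2Cl2, −78 °C; aq Rochelle salt
Reagents that add atoms: none
Why: 1,2-Reduction of the conjugated ester with i-Bu2AlH gives the dienol without touching alkene geometry or silyl ethers.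

Step 23
Reactants: 28 C15 alcohol
Product: 29 (2E,4E)-5-[(3R,4S)-3,4-bis(tert-butyldimethylsilyloxy)-2,6,6-trimethylcyclohex-1-en-1-yl]-3-methylpenta-2,4-dienal
Conditions: MnO2, CH2Cl2, rt, dark
Reagents that add atoms: none
Why: Allylic alcohol oxidation with MnO2 is neutral and should preserve the E,E geometry.

Step 24
Reactants: 29 C15 aldehyde
Product: 30 (2E,4E,6E)-7-[(3R,4S)-3,4-bis(tert-butyldimethylsilyloxy)-2,6,6-trimethylcyclohex-1-en-1-yl]-5-methylhepta-2,4,6-trienal
Conditions: Ph3P=CHCHO, toluene, 80 °C, dark
Reagents that add atoms: (triphenylphosphoranylidene)acetaldehyde, O=CC=P(c1ccccc1)(c1ccccc1)c1ccccc1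
Why: Wittig reaction with the stabilised formyl ylide adds two carbons as an E enal in one step, and the longer, less electrophilic product aldehyde should react more slowly than the substrate, which limits double homologation.

Step 25
Reactants: 31 (E)-3-methylpent-2-en-4-yn-1-ol
Product: 34 (E)-3-methyl-5-(trimethylsilyl)pent-2-en-4-yn-1-ol, via dilithio enynolate 32 (not isolated), via bis(trimethylsilyl) derivative 33 (not isolated)
Conditions: n-BuLi (2.1 equiv), THF, −78 °C; Me3SiCl (2.2 equiv), −78 °C to rt; then 1 M HCl, THF, rt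
Reagents that add atoms: chlorotrimethylsilane, C[Si](C)(C)Cl; n-butyllithium, [Li]CCCC (its lithium stays only in 32)
Why: C,O-bis-silylation of the dianion and selective hydrolysis of the labile O–Si bond cap the acidic alkyne C–H, so that the phosphonate CH2 will be the only acidic site in step 28.

Step 26
Reactants: 34 C-silyl enynol
Product: 35 [(E)-5-bromo-3-methylpent-3-en-1-yn-1-yl]trimethylsilane
Conditions: PBr3 (0.4 equiv), Et2O, 0 °C
Reagents that add atoms: phosphorus tribromide, BrP(Br)Br
Why: Bromination of the primary allylic alcohol through its phosphite ester is an SN2 displacement at the unhindered CH2 and should keep the E alkene.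

Step 27
Reactants: 35 allylic bromide
Product: 36 diethyl [(E)-3-methyl-5-(trimethylsilyl)pent-2-en-4-yn-1-yl]phosphonate
Conditions: P(OEt)3, neat, 120 °C
Reagents that add atoms: triethyl phosphite, CCOP(OCC)OCC
Why: Michaelis–Arbuzov reaction of a primary allylic bromide, driven by loss of volatile bromoethane.

Step 28
Reactants: 30 C17 aldehyde; 36 C6 phosphonate
Product: 38 {(3E,5E,7E,9E,11E)-12-[(3R,4S)-3,4-bis(tert-butyldimethylsilyloxy)-2,6,6-trimethylcyclohex-1-en-1-yl]-3,10-dimethyldodeca-3,5,7,9,11-pentaen-1-yn-1-yl}trimethylsilane, via sodiated C6 phosphonate 37 (not isolated)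
Conditions: 36, NaN(SiMe3)2, THF, −78 °C; then 30, −78 to 0 °C, dark
Reagents that add atoms: sodium hexamethyldisilazide, [Na]N([Si](C)(C)C)[Si](C)(C)C (its sodium stays only in 37)
Why: Horner–Wadsworth–Emmons olefination of an enal with an allylic phosphonate anion should form the new disubstituted alkene E, and any minor Z isomer can be removed by chromatography.

Step 29
Reactants: 38 silylated hexaenyne
Product: 39 (1S,2R)-4-[(1E,3E,5E,7E,9E)-3,10-dimethyldodeca-1,3,5,7,9-pentaen-11-yn-1-yl]-3,5,5-trimethylcyclohex-3-ene-1,2-diol (cis diol; carotenoid numbering 3'S,4'R)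
Conditions: Bu4NF (excess), THF, 0 °C to rt, dark
Reagents that add atoms: none
Why: Global fluoride desilylation removes both O-silyl groups and the alkynyl silyl group in one basic operation, which avoids acid that would ionise the allylic C4' carbinol.

Step 30
Reactants: 18 (Z)-β-iodo dienoic acid; 39 hexaenyne diol
Product: 41 target CNP0216838.1, via dienynoic acid 40 (not isolated)
Conditions: Pd(PPh3)4 (5 mol %), CuI (10 mol %), Et3N, DMF, rt, dark, argon
Reagents that add atoms: none
Why: Sonogashira coupling followed in the same flask by 5-exo-dig lactonisation: the iodoalkene couples with retention, the carboxylate held cis to the new alkyne adds to it anti to the activating metal, and protodemetalation should leave the Z-ylidene butenolide, the three free hydroxyls being inert under these mild basic conditions.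

Compound list
1 | ketoisophorone | CC1=CC(=O)CC(C)(C)C1=O | starting material
2 | (6R)-2,2,6-trimethylcyclohexane-1,4-dione | O=C1C(C)(C)CC(=O)C[C@H]1C | intermediate
3 | (4R,6R)-4-hydroxy-2,2,6-trimethylcyclohexanone | O=C1C(C)(C)C[C@H](O)C[C@H]1C | intermediate
4 | (4R,6R)-4-(TBS-oxy)-2,2,6-trimethylcyclohexanone | O=C1C(C)(C)C[C@H](O[Si](C)(C)C(C)(C)C)C[C@H]1C | intermediate
5 | lithium enolate of 4 (not isolated) | CC1=C(O[Li])C(C)(C)C[C@H](O[Si](C)(C)C(C)(C)C)C1 | intermediate
6 | (4R)-4-(TBS-oxy)-2,6,6-trimethylcyclohex-1-en-1-yl triflate | CC1=C(OS(=O)(=O)C(F)(F)F)C(C)(C)C[C@H](O[Si](C)(C)C(C)(C)C)C1 | intermediate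
7 | methyl (4R)-4-(TBS-oxy)-2,6,6-trimethylcyclohex-1-ene-1-carboxylate | CC1=C(C(=O)OC)C(C)(C)C[C@H](O[Si](C)(C)C(C)(C)C)C1 | intermediate
8 | [(4R)-4-(TBS-oxy)-2,6,6-trimethylcyclohex-1-en-1-yl]methanol | CC1=C(CO)C(C)(C)C[C@H](O[Si](C)(C)C(C)(C)C)C1 | intermediate
9 | (1R,4S,6R) anti epoxy alcohol | OC[C@@]12O[C@]1(C)C[C@@H](O[Si](C)(C)C(C)(C)C)CC2(C)C | intermediate
10 | (1S,4S,6R) epoxy aldehyde | O=C[C@@]12O[C@]1(C)C[C@@H](O[Si](C)(C)C(C)(C)C)CC2(C)C | intermediate
11 | silylated (E)-iodoalkenyl epoxide | I/C=C/[C@@]12O[C@]1(C)C[C@@H](O[Si](C)(C)C(C)(C)C)CC2(C)C | intermediate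
12 | (1R,3S,6S)-6-[(E)-2-iodoethenyl]-1,5,5-trimethyl-7-oxabicyclo[4.1.0]heptan-3-ol | I/C=C/[C@@]12O[C@]1(C)C[C@@H](O)CC2(C)C | intermediate
13 | methyl 3-(trimethylsilyl)propiolate | COC(=O)C#C[Si](C)(C)C | starting material
14 | methyl (E)-2-(tributylstannyl)-3-(trimethylsilyl)prop-2-enoate (not isolated) | C[Si](C)(C)/C=C(\C(=O)OC)[Sn](CCCC)(CCCC)CCCC | intermediate
15 | hydroxy epoxy silyl dienoate | C[Si](C)(C)/C=C(\C(=O)OC)/C=C/[C@@]12O[C@]1(C)C[C@@H](O)CC2(C)C | intermediate
16 | oxanorbornane silyl dienoate | C[Si](C)(C)/C=C(\C(=O)OC)/C=C/[C@@]12O[C@@H](CC1(C)C)C[C@@]2(C)O | intermediate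
17 | oxanorbornane (Z)-β-iodo dienoate | I/C=C(\C(=O)OC)/C=C/[C@@]12O[C@@H](CC1(C)C)C[C@@]2(C)O | intermediate
18 | oxanorbornane (Z)-β-iodo dienoic acid | I/C=C(\C(O)=O)/C=C/[C@@]12O[C@@H](CC1(C)C)C[C@@]2(C)O | intermediate
19 | (4R) silyloxy pivalate | CC1=C(COC(=O)C(C)(C)C)C(C)(C)C[C@H](O[Si](C)(C)C(C)(C)C)C1 | intermediate
20 | (4S) 3-oxo silyloxy pivalate | CC1=C(COC(=O)C(C)(C)C)C(C)(C)C[C@H](O[Si](C)(C)C(C)(C)C)C1=O | intermediate
21 | (3R,4S) cis 3-hydroxy-4-silyloxy pivalate | CC1=C(COC(=O)C(C)(C)C)C(C)(C)C[C@H](O[Si](C)(C)C(C)(C)C)[C@@H]1O | intermediate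
22 | (3R,4S) bis(silyloxy) pivalate | CC1=C(COC(=O)C(C)(C)C)C(C)(C)C[C@H](O[Si](C)(C)C(C)(C)C)[C@@H]1O[Si](C)(C)C(C)(C)C | intermediate
23 | (3R,4S) bis(silyloxy) allylic alcohol | CC1=C(CO)C(C)(C)C[C@H](O[Si](C)(C)C(C)(C)C)[C@@H]1O[Si](C)(C)C(C)(C)C | intermediate
24 | (3R,4S) bis(silyloxy) C10 aldehyde | CC1=C(C=O)C(C)(C)C[C@H](O[Si](C)(C)C(C)(C)C)[C@@H]1O[Si](C)(C)C(C)(C)C | intermediate
25 | triethyl (E)-3-methyl-4-phosphonocrotonate | CCOC(=O)/C=C(\C)CP(=O)(OCC)OCC | starting material
26 | lithiated C5 phosphonate (not isolated) | CCOC(=O)/C=C(\C)C([Li])P(=O)(OCC)OCC | intermediate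
27 | C15 trienoate | CC1=C(/C=C/C(C)=C/C(=O)OCC)C(C)(C)C[C@H](O[Si](C)(C)C(C)(C)C)[C@@H]1O[Si](C)(C)C(C)(C)C | intermediate
28 | C15 alcohol | CC1=C(/C=C/C(C)=C/CO)C(C)(C)C[C@H](O[Si](C)(C)C(C)(C)C)[C@@H]1O[Si](C)(C)C(C)(C)C | intermediate
29 | C15 aldehyde | CC1=C(/C=C/C(C)=C/C=O)C(C)(C)C[C@H](O[Si](C)(C)C(C)(C)C)[C@@H]1O[Si](C)(C)C(C)(C)C | intermediate
30 | C17 aldehyde | CC1=C(/C=C/C(C)=C/C=C/C=O)C(C)(C)C[C@H](O[Si](C)(C)C(C)(C)C)[C@@H]1O[Si](C)(C)C(C)(C)C | intermediate
31 | (E)-3-methylpent-2-en-4-yn-1-ol | C#C/C(C)=C/CO | starting material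
32 | dilithio enynolate (not isolated) | [Li]C#C/C(C)=C/CO[Li] | intermediate
33 | C,O-bis(trimethylsilyl) enynol (not isolated) | C[Si](C)(C)C#C/C(C)=C/CO[Si](C)(C)C | intermediate
34 | (E)-3-methyl-5-(trimethylsilyl)pent-2-en-4-yn-1-ol | C[Si](C)(C)C#C/C(C)=C/CO | intermediate
35 | [(E)-5-bromo-3-methylpent-3-en-1-yn-1-yl]trimethylsilane | C[Si](C)(C)C#C/C(C)=C/CBr | intermediate
36 | diethyl [(E)-3-methyl-5-(trimethylsilyl)pent-2-en-4-yn-1-yl]phosphonate | C[Si](C)(C)C#C/C(C)=C/CP(=O)(OCC)OCC | intermediate
37 | sodiated C6 phosphonate (not isolated) | C[Si](C)(C)C#C/C(C)=C/C([Na])P(=O)(OCC)OCC | intermediate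
38 | fully silylated hexaenyne | CC1=C(/C=C/C(C)=C/C=C/C=C/C=C(C)/C#C[Si](C)(C)C)C(C)(C)C[C@H](O[Si](C)(C)C(C)(C)C)[C@@H]1O[Si](C)(C)C(C)(C)C | intermediate
39 | hexaenyne cis diol (left half) | CC1=C(/C=C/C(C)=C/C=C/C=C/C=C(C)/C#C)C(C)(C)C[C@H](O)[C@@H]1O | intermediate
40 | dienynoic acid (not isolated) | CC1=C(/C=C/C(C)=C/C=C/C=C/C=C(C)/C#C/C=C(\C(O)=O)/C=C/[C@@]23O[C@@H](CC2(C)C)C[C@@]3(C)O)C(C)(C)C[C@H](O)[C@@H]1O | intermediate
41 | CNP0216838.1: (5Z)-5-{(2E,4E,6E,8E,10E)-11-[(3R,4S)-3,4-dihydroxy-2,6,6-trimethylcyclohex-1-en-1-yl]-2,9-dimethylundeca-2,4,6,8,10-pentaen-1-ylidene}-3-{(E)-2-[(1R,2R,4S)-2-hydroxy-2,6,6-trimethyl-7-oxabicyclo[2.2.1]heptan-1-yl]ethenyl}furan-2(5H)-one | CC1=C(/C=C/C(C)=C/C=C/C=C/C=C(C)/C=C2C=C(/C=C/[C@@]34O[C@@H](CC3(C)C)C[C@@]4(C)O)C(=O)O/2)C(C)(C)C[C@H](O)[C@@H]1O | target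

Total step count: 30. Longest linear sequence: 19 steps (steps 1–6, 15–24 and 28–30).

Steps most likely to fail

Step 12. The acceptor-substituted diene may slow C6–O cleavage so much that the C5–O bond ionises instead and the ring contracts by a 1,2-shift, or the Lewis acid may strip the silyl group.
- Fallback: the order of ring closure and C–C coupling is reversed.
- Setting out from 12, the transannular opening is run on the alkenyl iodide (camphorsulfonic acid or BF3·OEt2, CH2Cl2, low temperature). This substrate carries neither ester nor silane, and its allylic C6–O bond is clearly the more labile one.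
- This should give the oxanorbornane iodoalkene F1.
- Stille coupling of F1 with stannane 14, prepared as in step 11, comes back to the route at 16.

Step 16. Hydrogen abstraction at C4' may stall because the neighbouring silyloxy group deactivates and shields this C–H bond, so that oxidation drifts to the C5' methyl group or the material is slowly degraded.
- Fallback: the C4' oxygen is introduced later, on a conjugated triene ester in which the C4' methylene is more strongly activated.
- Setting out from 8, MnO2 oxidation should give the 3'-silyloxy C10 aldehyde F2, and olefination with 26 as in step 21 the 3'-silyloxy C15 trienoate F3.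
- Excess activated MnO2, the reagent that converts retinoate esters into their 4-oxo derivatives, should then oxidise the ring methylene to the 4'-oxo C15 trienoate F4.
- L-Selectride at −78 °C should deliver hydride anti to the silyl ether and give the cis 4'-hydroxy C15 trienoate F5.
- TBSOTf with 2,6-lutidine comes back to the route at 27.

Step 30. The one-flask process may suffer from 6-endo closure to the pyranone, oxidative dimerisation of the alkyne, or E/Z isomerisation of the polyene during prolonged contact with palladium and copper.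
- Fallback: coupling and ring closure are separated, and the ring is closed with silver.
- Setting out from 17 and 39, Sonogashira coupling of the ester, which cannot cyclise, should give the methyl dienynoate F6.
- Mild saponification (LiOH, or Me3SnOH) comes back to the route at 40, now isolated.
- AgNO3 (cat.) in acetone in the dark, the known selective 5-exo-dig lactonisation of (Z)-2-en-4-ynoic acids, takes 40 to 41.

Further compounds
F1 | step 12 | oxanorbornane iodoalkene, (1R,2R,4S)-1-[(E)-2-iodoethenyl]-2,6,6-trimethyl-7-oxabicyclo[2.2.1]heptan-2-ol | I/C=C/[C@@]12O[C@@H](CC1(C)C)C[C@@]2(C)O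
F2 | step 16 | 3'-silyloxy C10 aldehyde, (4R)-4-(TBS-oxy)-2,6,6-trimethylcyclohex-1-ene-1-carbaldehyde | CC1=C(C=O)C(C)(C)C[C@H](O[Si](C)(C)C(C)(C)C)C1
F3 | step 16 | 3'-silyloxy C15 trienoate | CC1=C(/C=C/C(C)=C/C(=O)OCC)C(C)(C)C[C@H](O[Si](C)(C)C(C)(C)C)C1
F4 | step 16 | 4'-oxo C15 trienoate | CC1=C(/C=C/C(C)=C/C(=O)OCC)C(C)(C)C[C@H](O[Si](C)(C)C(C)(C)C)C1=O
F5 | step 16 | cis 4'-hydroxy C15 trienoate | CC1=C(/C=C/C(C)=C/C(=O)OCC)C(C)(C)C[C@H](O[Si](C)(C)C(C)(C)C)[C@@H]1O
F6 | step 30 | methyl dienynoate | CC1=C(/C=C/C(C)=C/C=C/C=C/C=C(C)/C#C/C=C(\C(=O)OC)/C=C/[C@@]23O[C@@H](CC2(C)C)C[C@@]3(C)O)C(C)(C)C[C@H](O)[C@@H]1O
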